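## Structural features

- The target joins two flavonoid units through one C–C bond. The first is an isoflavan: benzo ring A with 7-OH, pyran ring C, and ring B (3-hydroxy-2,4-dimethoxyphenyl) on C3. The second is a naringenin-type flavanone: phloroglucinol ring D, pyranone ring E, and ring F (4-hydroxyphenyl) on C2. Isoflavan C4 is bonded to flavanone C6, the ring D carbon between the 5-OH and 7-OH groups.
- C3 and C4 of ring C are adjacent stereocentres, trans, (3R,4S). C4 is a triarylmethine-like carbon flanked by an ortho-oxygenated ring A and a doubly ortho-oxygenated ring D.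
- The third stereocentre, flavanone C2 (S), is remote and receives no relay from the isoflavan.
- The flavanone is fragile: base opens ring E to the chalcone, which racemises C2. With both ortho oxygens of ring D free, reclosure can also give the 8-linked isomer (Wessely–Moser rearrangement).
- The four phenols are oxidation-prone, and the C4–ring D bond is benzylic to electron-rich rings, so strong acid is best avoided late in the route.
- The real difficulty is absolute and relative control at the congested C3/C4 pair, together with an unambiguous 6-linkage of the flavanone.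
- The key step uses the fact that C2 of ring C is a single carbon between O1 and C3. Ring C is therefore ring A, C4, C3 and their aryl groups (a 2-hydroxyphenyl triarylethene) plus one carbon, which CO can deliver as the lactone carbonyl.

## Logic of the disconnections

- **27 to 26.** The five O–CH2Ph bonds are cut. One neutral hydrogenolysis at the end keeps every phenol masked while base or organometallics are in use. The forward step must spare the flavanone C2–O1 bond and the ketone.
- **26 to 24 and 25.** The flavanone C2–aryl bond (ring E to ring F) is cut. The remote C2 centre can only be set by a reagent, and a flat enone acceptor in ring E turns this into a catalyst-controlled choice of face. Ring F is bought as 25. The forward step must deliver the aryl group to the Re face of C2 without base, so that ring E does not open.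
- **24 to 22.** The O1–C2 and C2–C3 bonds of ring E are cut (C2 comes from a one-carbon amide acetal), together with the O–CH2OMe bond. Only the oxygen para to the isoflavan is unmasked when ring E closes, so the 6-linkage is fixed by the protecting-group pattern. The forward step needs condensation at a hindered acetyl group and one mild acid treatment.
- **22 to 20.** The bond between ring D and the acetyl carbon is cut. The methoxymethyl ether directs lithiation to the position between itself and a benzyloxy group, so no acidic acylation is needed next to the C4–ring D bond. Ring D becomes symmetric again. The demand is site selectivity of the metalation.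
- **20 to 19 to 18.** The O1–C2 ether bond of ring C is cut (phenol plus primary alcohol), and C2 is then raised to the lactone oxidation level. This turns C2 into a carbonyl carbon. The reduction must not epimerise C3, and the etherification has only one phenol and one alcohol to pair.
- **18 to 16 and 17.** The C2–C3 and O1–C2 bonds are cut. Ring C and both stereocentres collapse into a planar, stable alkene and a one-carbon gas. The forward step needs palladium at C3, hydrogen at C4, control of the C4 face, and lactonisation faster than any direct C–O closure.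
- **16 to 8 and 13 (through 14 and 15).** The C3=C4 bond is cut as a C–C bond formed by a benzylic nucleophile on a diaryl ketone, followed by loss of water. The ketone has no alpha hydrogen and ring B leaves as a simple benzyl unit. The addition must succeed on a hindered ketone that carries a phenoxide, and the elimination must be run under equilibrating conditions so that one alkene geometry results.
- **8 to 7 to 5 and 3 (through 6).** The bond from ring A to the future C4 is cut. Bromine marks the ring A carbon and the aldehyde of 3 cannot enolise. The phenol of 5 is carried as its lithium salt, which saves a protecting group. Oxidation of 7 has to tolerate the free phenol.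
- **3 to 2 to 1; 5 to 4; 13 to 12 to 11 to 10 to 9.** Only O–alkyl bonds, one C–Cl bond, one oxidation level and one aryl–CHO bond are cut.
  - In 1 the para oxygen is differentiated from the two chelated ortho oxygens at the outset. The whole ring D regiochemistry rests on this.
  - In 4 the hydroxyl remote from bromine is benzylated.
  - 9 is benzylated before formylation so that the electrophile enters ortho to a methoxy group and not para to a free hydroxyl.

## Other disconnections considered

**Alternative 1:** The cut is inside ring D (flavanone C4a–C5). The phloroglucinol ring is built de novo from the pyranone A2, which already carries the trans-isoflavan-4-yl group on its C3.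
- Forward key step: Mg(OMe)2 in methanol would open A2 to a magnesium-chelated triketo ester. Its terminal methylene would attack the ester carbon in a Claisen-type closure and the ring would aromatise to the acetylphloroglucinol A1.
- In its favour: the acetyl group arrives with ring D, so no late C-acylation or metalation is needed on a polyaryl substrate. On this point it is better than the chosen plan. C4 would be set earlier under substrate control, by attack of the nucleophilic pyranone C3 on an isoflavan C4 cation anti to the C3 aryl group, so only C3 needs a catalyst.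
- Against it: A1 has three free phenols on ring D, two of them ortho to the acetyl group, so flavanone closure can go to either oxygen and give the 6- or the 8-linked isomer. Selective protection would have to be added. The triketo ester can also close by the aldol mode to a resorcylate, and the carbon next to its ester bears the bulky isoflavanyl group.
- Comparison: both plans need the same late C2 control. On stereocontrol at C3/C4 the two are comparable in risk (substrate control there, ligand control here). On step economy the alternative is probably longer, through pyranone side-chain construction and re-protection.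

**Alternative 2:** The cuts are C3–C4 and O1–C2. The C2 carbon comes as the aldehyde carbon of A5.
- Forward key step: base would expel sulfinate from the sulfone A4 to give an ortho-quinone methide. The enamine of A5 with a chiral secondary amine would add to C4, and the phenoxide would close onto the aldehyde to give the lactol A3.
- In its favour: the reaction type is established for simpler quinone methides, which makes it better than the chosen plan on precedent. It needs no pressure equipment. A4 should come in one step from a carbinol of the type of 7, so the ketone, Grignard and dehydration steps disappear. The lactol needs about as many steps to reach ring C as the lactone does. On step economy it is equal or slightly better.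
- Against it: this quinone methide carries a strongly donating, doubly ortho-substituted aryl group on the methide carbon, which lowers its electrophilicity and blocks approach. A5 is an enolisable arylacetaldehyde prone to self-condensation, and its enamine is conjugated and less nucleophilic.
- Comparison: the C–C bond is made at the most hindered carbon of the molecule, whereas the chosen plan places only a hydrogen atom there. The chosen plan also uses a stable alkene and draws C2 from CO. Both can correct C3 by epimerisation next to a carbonyl.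

**Alternative 3:** The cut is C4–C4a.
- Forward key step: acid would ionise the benzylic alcohol A7 to a cation stabilised by the trioxygenated ring D. The tethered 3-(benzyloxy)phenyl ether would attack through the carbon para to its benzyloxy group (intramolecular Friedel–Crafts alkylation) and give the isoflavan A6, trans by control from C3.
- In its favour: the reaction type is robust and the cation forms under very mild acid. The product is already at the isoflavan oxidation level, so lactone reduction and etherification are not needed. It is better than the chosen plan on precedent and on steps after the key step.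
- Against it: C3 must be set beforehand in an acyclic precursor, which costs auxiliary or catalyst steps. The cation can lose the adjacent C–H proton to give a stilbene, and reprotonation would scramble that same stereocentre. Attack at the ring carbon between the two oxygens would give a regioisomer.
- Comparison: the chosen plan sets C3 and C4 in one catalytic event from an achiral alkene and keeps C3 correctable, but it rests on an untested enantioselective step. The alternative rests on known steps, but with a real risk to configurational integrity.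

Key step: step 11

Remarks on the chemistry:
- The target is (2S) in the flavanone and (3R,4S), trans, in the isoflavan. Alkene 16 and lactone 18 are consistent with it in constitution and configuration. Syn addition to the two alkene geometries gives opposite C3 configurations for the same C4 face, so convergence of both geometries is not assured. 16 is therefore prepared and used as the single (Z) isomer (rings A and B trans).
- Assumption: in steps 11 and 16 the ligand enantiomer written is the one taken to give the required sense. If the sense is the opposite, the antipodal ligand is used and nothing else changes.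

## Route

Step 1
Reactants: 1 2,4,6-trihydroxybenzaldehyde
Product: 2 2,6-dihydroxy-4-(methoxymethoxy)benzaldehyde
Conditions: MOMCl (1.05 equiv), i-Pr2NEt (1.1 equiv), THF/CH2Cl2, −20 → 0 °C
Reagents that add atoms: chloromethyl methyl ether, COCCl
Why: Williamson-type O-alkylation; the 4-OH is the most acidic hydroxyl and the only one not hydrogen-bonded to the formyl group, so one equivalent of electrophile should react there first.

Step 2
Reactants: 2 2,6-dihydroxy-4-(methoxymethoxy)benzaldehyde
Product: 3 2,6-bis(benzyloxy)-4-(methoxymethoxy)benzaldehyde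
Conditions: BnBr (2.4 equiv), K2CO3, DMF, 60 °C
Reagents that add atoms: benzyl bromide, BrCc1ccccc1
Why: Williamson etherification of the two chelated hydroxyls, which need heat and a polar solvent; the methoxymethyl ether and the aldehyde are inert to carbonate.

Step 3
Reactants: 4 4-bromoresorcinol
Product: 5 5-(benzyloxy)-2-bromophenol
Conditions: BnBr (1.0 equiv), K2CO3 (1.0 equiv), acetone, rt → 50 °C
Reagents that add atoms: benzyl bromide, BrCc1ccccc1
Why: Williamson monoalkylation; the hydroxyl para to bromine is unhindered and gives the more nucleophilic phenoxide, while the hydroxyl next to bromine is shielded and its phenoxide is inductively stabilised; dibenzyl ether and regioisomer are removed by chromatography.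

Step 4
Reactants: 5 5-(benzyloxy)-2-bromophenol; 3 2,6-bis(benzyloxy)-4-(methoxymethoxy)benzaldehyde
Product: 7 5-(benzyloxy)-2-{[2,6-bis(benzyloxy)-4-(methoxymethoxy)phenyl](hydroxy)methyl}phenol (racemic), via lithium 5-(benzyloxy)-2-lithiophenolate 6 (not isolated)
Conditions: n-BuLi (2.1 equiv), THF, −78 → −20 °C; then 3, −78 → 0 °C; aq. NH4Cl, neutral work-up
Reagents that add atoms: none
Why: O-lithiation followed by bromine–lithium exchange gives the C,O-dilithio species, which adds to the non-enolisable aldehyde (1,2-addition); the new carbinol centre is lost in the next step, so its configuration is irrelevant.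

Step 5
Reactants: 7 the diaryl carbinol
Product: 8 [4-(benzyloxy)-2-hydroxyphenyl][2,6-bis(benzyloxy)-4-(methoxymethoxy)phenyl]methanone
Conditions: MnO2 (activated, 15 equiv), CH2Cl2, rt
Reagents that add atoms: none
Why: MnO2 oxidation of a doubly benzylic alcohol under neutral conditions; the product is a hydrogen-bonded 2-hydroxybenzophenone, and neutral conditions avoid ionisation of the acid-labile carbinol.

Step 6
Reactants: 9 2,6-dimethoxyphenol
Product: 10 2-(benzyloxy)-1,3-dimethoxybenzene
Conditions: BnBr, K2CO3, DMF, 60 °C
Reagents that add atoms: benzyl bromide, BrCc1ccccc1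
Why: Williamson etherification; masking the hydroxyl also switches off its para-directing effect before the formylation.

Step 7
Reactants: 10 2-(benzyloxy)-1,3-dimethoxybenzene
Product: 11 3-(benzyloxy)-2,4-dimethoxybenzaldehyde
Conditions: POCl3 (1.5 equiv), DMF, 0 → 70 °C; then H2O
Reagents that add atoms: N,N-dimethylformamide, CN(C)C=O; water, O
Why: Vilsmeier–Haack formylation; in a 1,2,3-trioxygenated benzene the central alkoxy group is twisted out of conjugation, so the electrophile enters ortho to one methoxy group and para to the other, which is the ring B pattern.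

Step 8
Reactants: 11 3-(benzyloxy)-2,4-dimethoxybenzaldehyde
Product: 12 [3-(benzyloxy)-2,4-dimethoxyphenyl]methanol
Conditions: NaBH4, MeOH/THF, 0 °C
Reagents that add atoms: none
Why: Hydride reduction of an aryl aldehyde to the benzylic alcohol.

Step 9
Reactants: 12 [3-(benzyloxy)-2,4-dimethoxyphenyl]methanol
Product: 13 2-(benzyloxy)-4-(chloromethyl)-1,3-dimethoxybenzene
Conditions: SOCl2 (1.2 equiv), pyridine (1.3 equiv), CH2Cl2, 0 °C; used at once without chromatography
Reagents that add atoms: thionyl chloride, O=S(Cl)Cl
Why: Chlorodehydroxylation through the chlorosulfite; pyridine traps HCl so that the electron-rich benzylic chloride does not self-alkylate.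

Step 10
Reactants: 13 2-(benzyloxy)-4-(chloromethyl)-1,3-dimethoxybenzene; 8 the 2-hydroxybenzophenone
Product: 16 5-(benzyloxy)-2-{(Z)-1-[2,6-bis(benzyloxy)-4-(methoxymethoxy)phenyl]-2-[3-(benzyloxy)-2,4-dimethoxyphenyl]ethenyl}phenol, via [3-(benzyloxy)-2,4-dimethoxybenzyl]magnesium chloride 14 (not isolated), via the tertiary alcohol 15 (not isolated)
Conditions: 13, Mg turnings, THF, 0 °C (slow addition); then 8 (0.3 equiv relative to 13), 0 °C → rt; aq. NH4Cl; then PPTS (cat.), toluene, 60 °C; crystallisation
Reagents that add atoms: none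
Why: Grignard addition in which the first equivalent forms the magnesium phenoxide and the second adds to the chelated ketone, which has no alpha hydrogen; the tertiary diaryl carbinol then ionises under mild acid (E1 dehydration), and reversible protonation at C3 should equilibrate the alkene toward the (Z) isomer, where rings A and B form a trans-stilbene unit and the perpendicular ring D sits cis to ring B.

Step 11
Reactants: 16 the (Z)-triarylethene; 17 carbon monoxide
Product: 18 (3R,4S)-7-(benzyloxy)-4-[2,6-bis(benzyloxy)-4-(methoxymethoxy)phenyl]-3-[3-(benzyloxy)-2,4-dimethoxyphenyl]-3,4-dihydro-2H-chromen-2-one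
Conditions: Pd(OAc)2 (5 mol %), (R)-DTBM-SEGPHOS (6 mol %), CO/H2 (10:1, 30 bar), toluene, 90 °C
Reagents that add atoms: none
Why: Proposed new method: a palladium hydride formed from Pd(OAc)2, the bisphosphine and H2 (or the phenol O–H) should add across C3=C4 with hydrogen to the diaryl carbon C4 and palladium to C3, where ring B gives benzylic (eta-3) stabilisation and the metal avoids the carbon between two ortho-substituted rings; CO then inserts into the C3–Pd bond with retention (C2–C3 bond) and the ring A phenol captures the acylpalladium (O1–C2 bond), the closest known reaction types being the palladium-catalysed cyclocarbonylation of 2-vinylphenols and 2-allylphenols to lactones and the asymmetric hydroalkoxycarbonylation of vinylarenes. Ring C closes as a six-membered lactone by 6-exo-trig acyl transfer to the phenol oxygen (equivalently C–O reductive elimination from an acyl aryloxy palladium chelate), whereas the five-membered lactone would need palladium on C4 and a quaternary centre. C4 is set by the ligand, which must deliver hydride to the Re face of C4 (priority ring D, ring A, C3); the palladium-binding phenol of ring A and the perpendicular, doubly ortho-substituted ring D are the two very different groups the chiral pocket has to tell apart. C3 follows from syn addition to the single (Z) geometry and retentive CO insertion, which gives the trans (3R,4S) lactone directly. C3 is alpha to the lactone carbonyl and benzylic, and trans is its thermodynamic configuration, so adventitious base cannot erode it. The step needs regioselectivity (benzylic stabilisation at C3, shielding of C4), preference for CO insertion over direct C–O coupling to a dihydrobenzofuran (CO pressure), and survival of the methoxymethyl and benzyl ethers (acid-free homogeneous conditions).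

Step 12
Reactants: 18 the trans lactone
Product: 19 (2R,3S)-3-[4-(benzyloxy)-2-hydroxyphenyl]-3-[2,6-bis(benzyloxy)-4-(methoxymethoxy)phenyl]-2-[3-(benzyloxy)-2,4-dimethoxyphenyl]propan-1-ol
Conditions: LiAlH4, THF, −20 → 0 °C; aq. potassium sodium tartrate
Reagents that add atoms: none
Why: Hydride reduction of an aryl ester lactone to phenol and primary alcohol; addition to the activated carbonyl at low temperature should outrun enolisation, so C3 keeps its configuration, and benzyl and methoxymethyl ethers are inert.

Step 13
Reactants: 19 the phenol alcohol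
Product: 20 (3R,4S)-7-(benzyloxy)-4-[2,6-bis(benzyloxy)-4-(methoxymethoxy)phenyl]-3-[3-(benzyloxy)-2,4-dimethoxyphenyl]-3,4-dihydro-2H-chromene
Conditions: PPh3, DIAD, THF, 0 °C → rt
Reagents that add atoms: none
Why: Intramolecular Mitsunobu etherification (6-exo-tet displacement at the primary carbon by the only phenol present); no stereocentre is touched.

Step 14
Reactants: 20 the protected isoflavan
Product: 22 1-{2,4-bis(benzyloxy)-3-[(3R,4S)-7-(benzyloxy)-3-[3-(benzyloxy)-2,4-dimethoxyphenyl]-3,4-dihydro-2H-chromen-4-yl]-6-(methoxymethoxy)phenyl}ethan-1-one, via the ring D aryllithium 21 (not isolated)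
Conditions: n-BuLi (1.2 equiv), THF, −78 → −10 °C; then MeC(O)N(OMe)Me (2 equiv), −78 → 0 °C; aq. NH4Cl
Reagents that add atoms: N-methoxy-N-methylacetamide, CC(=O)N(C)OC
Why: Directed ortho-metalation; the chelating methoxymethyl ether and the neighbouring benzyloxy group together activate the ring D position between them (the two such positions are equivalent by rotation), and the stable tetrahedral adduct of the N-methoxy-N-methyl amide releases the methyl ketone only on work-up.

Step 15
Reactants: 22 the ring D methyl ketone
Product: 24 5,7-bis(benzyloxy)-6-[(3R,4S)-7-(benzyloxy)-3-[3-(benzyloxy)-2,4-dimethoxyphenyl]-3,4-dihydro-2H-chromen-4-yl]-4H-chromen-4-one, via the dimethylamino enone 23 (not isolated)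
Conditions: Me2NCH(OMe)2 (5 equiv), toluene, 100 °C; evaporate; then HCl (1 M in MeOH)/THF, 40 °C
Reagents that add atoms: N,N-dimethylformamide dimethyl acetal, COC(OC)N(C)C
Why: Condensation of the amide acetal with the methyl ketone gives the enaminone; dilute acid then removes the methoxymethyl group (fast next to the carbonyl) and the freed phenol adds to the enaminone with loss of dimethylamine (addition–elimination) to close ring E; only the para oxygen is free, so only the 6-linked chromone can form.

Step 16
Reactants: 24 the chromone; 25 [4-(benzyloxy)phenyl]boronic acid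
Product: 26 (2S)-5,7-bis(benzyloxy)-2-[4-(benzyloxy)phenyl]-6-[(3R,4S)-7-(benzyloxy)-3-[3-(benzyloxy)-2,4-dimethoxyphenyl]-3,4-dihydro-2H-chromen-4-yl]-2,3-dihydro-4H-chromen-4-one
Conditions: Pd(OCOCF3)2 (10 mol %), (R)-t-BuPyOX (12 mol %), NH4PF6 (30 mol %), H2O (5 equiv), 25 (3 equiv), ClCH2CH2Cl, 50 °C
Reagents that add atoms: none
Why: Asymmetric conjugate addition of an arylboronic acid to a chromone under cationic divalent palladium with a pyridine-oxazoline ligand; the ligand must direct the aryl group to the Re face of C2 (priority O1, C3, H), which gives 2S independently of the distant isoflavan centres, and the base-free medium keeps ring E closed.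

Step 17
Reactants: 26 the pentabenzyl ether
Product: 27 (2S)-5,7-dihydroxy-6-[(3R,4S)-7-hydroxy-3-(3-hydroxy-2,4-dimethoxyphenyl)-3,4-dihydro-2H-chromen-4-yl]-2-(4-hydroxyphenyl)-2,3-dihydro-4H-chromen-4-one (target)
Conditions: H2 (1 atm), Pd/C (10 wt %), EtOAc/MeOH, rt; stopped at complete debenzylation
Reagents that add atoms: none
Why: Hydrogenolysis of the five benzyl ethers under neutral conditions, which neither open ring E nor touch the three stereocentres.

## Compound list

1 | 2,4,6-trihydroxybenzaldehyde | O=Cc1c(O)cc(O)cc1O | starting material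
2 | 2,6-dihydroxy-4-(methoxymethoxy)benzaldehyde | COCOc1cc(O)c(C=O)c(O)c1 | intermediate
3 | 2,6-bis(benzyloxy)-4-(methoxymethoxy)benzaldehyde | COCOc1cc(OCc2ccccc2)c(C=O)c(OCc2ccccc2)c1 | intermediate
4 | 4-bromoresorcinol (4-bromobenzene-1,3-diol) | Oc1ccc(Br)c(O)c1 | starting material
5 | 5-(benzyloxy)-2-bromophenol | Oc1cc(OCc2ccccc2)ccc1Br | intermediate
6 | lithium 5-(benzyloxy)-2-lithiophenolate | [Li]Oc1cc(OCc2ccccc2)ccc1[Li] | intermediate (not isolated)
7 | 5-(benzyloxy)-2-{[2,6-bis(benzyloxy)-4-(methoxymethoxy)phenyl](hydroxy)methyl}phenol (racemic) | COCOc1cc(OCc2ccccc2)c(C(O)c2ccc(OCc3ccccc3)cc2O)c(OCc2ccccc2)c1 | intermediate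
8 | [4-(benzyloxy)-2-hydroxyphenyl][2,6-bis(benzyloxy)-4-(methoxymethoxy)phenyl]methanone | COCOc1cc(OCc2ccccc2)c(C(=O)c2ccc(OCc3ccccc3)cc2O)c(OCc2ccccc2)c1 | intermediate
9 | 2,6-dimethoxyphenol | COc1cccc(OC)c1O | starting material
10 | 2-(benzyloxy)-1,3-dimethoxybenzene | COc1cccc(OC)c1OCc1ccccc1 | intermediate
11 | 3-(benzyloxy)-2,4-dimethoxybenzaldehyde | COc1ccc(C=O)c(OC)c1OCc1ccccc1 | intermediate
12 | [3-(benzyloxy)-2,4-dimethoxyphenyl]methanol | COc1ccc(CO)c(OC)c1OCc1ccccc1 | intermediate
13 | 2-(benzyloxy)-4-(chloromethyl)-1,3-dimethoxybenzene | COc1ccc(CCl)c(OC)c1OCc1ccccc1 | intermediate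
14 | [3-(benzyloxy)-2,4-dimethoxybenzyl]magnesium chloride | COc1ccc(C[Mg]Cl)c(OC)c1OCc1ccccc1 | intermediate (not isolated)
15 | 5-(benzyloxy)-2-{1-[2,6-bis(benzyloxy)-4-(methoxymethoxy)phenyl]-2-[3-(benzyloxy)-2,4-dimethoxyphenyl]-1-hydroxyethyl}phenol (racemic) | COCOc1cc(OCc2ccccc2)c(C(O)(Cc2ccc(OC)c(OCc3ccccc3)c2OC)c2ccc(OCc3ccccc3)cc2O)c(OCc2ccccc2)c1 | intermediate (not isolated)
16 | 5-(benzyloxy)-2-{(Z)-1-[2,6-bis(benzyloxy)-4-(methoxymethoxy)phenyl]-2-[3-(benzyloxy)-2,4-dimethoxyphenyl]ethenyl}phenol | COc1ccc(/C=C(/c2ccc(OCc3ccccc3)cc2O)c2c(OCc3ccccc3)cc(OCOC)cc2OCc2ccccc2)c(OC)c1OCc1ccccc1 | intermediate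
17 | carbon monoxide | [C-]#[O+] | starting material
18 | (3R,4S)-7-(benzyloxy)-4-[2,6-bis(benzyloxy)-4-(methoxymethoxy)phenyl]-3-[3-(benzyloxy)-2,4-dimethoxyphenyl]-3,4-dihydro-2H-chromen-2-one | COc1ccc([C@@H]2C(=O)Oc3cc(OCc4ccccc4)ccc3[C@H]2c2c(OCc3ccccc3)cc(OCOC)cc2OCc2ccccc2)c(OC)c1OCc1ccccc1 | intermediate
19 | (2R,3S)-3-[4-(benzyloxy)-2-hydroxyphenyl]-3-[2,6-bis(benzyloxy)-4-(methoxymethoxy)phenyl]-2-[3-(benzyloxy)-2,4-dimethoxyphenyl]propan-1-ol | COc1ccc([C@H](CO)[C@@H](c2ccc(OCc3ccccc3)cc2O)c2c(OCc3ccccc3)cc(OCOC)cc2OCc2ccccc2)c(OC)c1OCc1ccccc1 | intermediate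
20 | (3R,4S)-7-(benzyloxy)-4-[2,6-bis(benzyloxy)-4-(methoxymethoxy)phenyl]-3-[3-(benzyloxy)-2,4-dimethoxyphenyl]-3,4-dihydro-2H-chromene | COc1ccc([C@@H]2COc3cc(OCc4ccccc4)ccc3[C@H]2c2c(OCc3ccccc3)cc(OCOC)cc2OCc2ccccc2)c(OC)c1OCc1ccccc1 | intermediate
21 | {2,4-bis(benzyloxy)-3-[(3R,4S)-7-(benzyloxy)-3-[3-(benzyloxy)-2,4-dimethoxyphenyl]-3,4-dihydro-2H-chromen-4-yl]-6-(methoxymethoxy)phenyl}lithium | COc1ccc([C@@H]2COc3cc(OCc4ccccc4)ccc3[C@H]2c2c(OCc3ccccc3)cc(OCOC)c([Li])c2OCc2ccccc2)c(OC)c1OCc1ccccc1 | intermediate (not isolated)
22 | 1-{2,4-bis(benzyloxy)-3-[(3R,4S)-7-(benzyloxy)-3-[3-(benzyloxy)-2,4-dimethoxyphenyl]-3,4-dihydro-2H-chromen-4-yl]-6-(methoxymethoxy)phenyl}ethan-1-one | COc1ccc([C@@H]2COc3cc(OCc4ccccc4)ccc3[C@H]2c2c(OCc3ccccc3)cc(OCOC)c(C(C)=O)c2OCc2ccccc2)c(OC)c1OCc1ccccc1 | intermediate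
23 | (2E)-1-{2,4-bis(benzyloxy)-3-[(3R,4S)-7-(benzyloxy)-3-[3-(benzyloxy)-2,4-dimethoxyphenyl]-3,4-dihydro-2H-chromen-4-yl]-6-(methoxymethoxy)phenyl}-3-(dimethylamino)prop-2-en-1-one | COc1ccc([C@@H]2COc3cc(OCc4ccccc4)ccc3[C@H]2c2c(OCc3ccccc3)cc(OCOC)c(C(=O)/C=C/N(C)C)c2OCc2ccccc2)c(OC)c1OCc1ccccc1 | intermediate (not isolated)
24 | 5,7-bis(benzyloxy)-6-[(3R,4S)-7-(benzyloxy)-3-[3-(benzyloxy)-2,4-dimethoxyphenyl]-3,4-dihydro-2H-chromen-4-yl]-4H-chromen-4-one | COc1ccc([C@@H]2COc3cc(OCc4ccccc4)ccc3[C@H]2c2c(OCc3ccccc3)cc3occc(=O)c3c2OCc2ccccc2)c(OC)c1OCc1ccccc1 | intermediate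
25 | [4-(benzyloxy)phenyl]boronic acid | OB(O)c1ccc(OCc2ccccc2)cc1 | starting material
26 | (2S)-5,7-bis(benzyloxy)-2-[4-(benzyloxy)phenyl]-6-[(3R,4S)-7-(benzyloxy)-3-[3-(benzyloxy)-2,4-dimethoxyphenyl]-3,4-dihydro-2H-chromen-4-yl]-2,3-dihydro-4H-chromen-4-one | COc1ccc([C@@H]2COc3cc(OCc4ccccc4)ccc3[C@H]2c2c(OCc3ccccc3)cc3c(c2OCc2ccccc2)C(=O)C[C@@H](c2ccc(OCc4ccccc4)cc2)O3)c(OC)c1OCc1ccccc1 | intermediate
27 | (2S)-5,7-dihydroxy-6-[(3R,4S)-7-hydroxy-3-(3-hydroxy-2,4-dimethoxyphenyl)-3,4-dihydro-2H-chromen-4-yl]-2-(4-hydroxyphenyl)-2,3-dihydro-4H-chromen-4-one | COc1ccc([C@@H]2COc3cc(O)ccc3[C@H]2c2c(O)cc3c(c2O)C(=O)C[C@@H](c2ccc(O)cc2)O3)c(OC)c1O | target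

## Step count and least certain steps

Total: 17 steps. Longest linear sequence: 12 steps (1 → 2 → 3 → 7 → 8 → 16 → 18 → 19 → 20 → 22 → 24 → 26 → 27; the branch from 9 is equally long).

**Step 11 (key step).**
- What may go wrong: the hindered, trisubstituted alkene may fail to insert into the palladium hydride, so there is no turnover. The hydride may be delivered with poor facial selectivity at C4. Direct C–O closure to a dihydrobenzofuran or simple alkene reduction may compete with CO insertion.
- Fallback (known chemistry, sets out from 8 and 14, returns at 18):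
  - A portion of 14 is quenched with CO2 to give [3-(benzyloxy)-2,4-dimethoxyphenyl]acetic acid F1.
  - Perkin-type condensation of 8 with F1 (Ac2O, Et3N, 110 °C) gives the 3,4-diarylcoumarin F2.
  - Dissolving-metal conjugate reduction (Mg, MeOH) gives the ring-opened methyl 2,3,3-triarylpropanoate F3 as a diastereomer mixture.
  - Relactonisation and equilibration at C3 (DBU, toluene, heat) give the racemic trans lactone F4.
  - Preparative chromatography on a chiral stationary phase gives 18; the (3S,4R) enantiomer F5 is set aside.

**Step 10.**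
- What may go wrong: the benzylic Grignard reagent may not add to the hindered ketone once it carries a magnesium phenoxide (electron transfer or recovery of ketone instead). Wurtz homocoupling may consume the chloride while the reagent is formed.
- Fallback (sets out from 8 and 10, returns at 16):
  - The small nucleophile MeMgBr adds to 8 to give the tertiary methyl carbinol F6, which is not isolated.
  - Mild acid dehydrates it to the 1,1-diarylethene F7.
  - 10 is brominated with NBS in MeCN to 3-(benzyloxy)-1-bromo-2,4-dimethoxybenzene F8.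
  - Heck arylation of F7 with F8 (Pd(OAc)2, P(o-tol)3, Et3N, DMF, 100 °C), then the same acid equilibration, gives 16.

**Step 14.**
- What may go wrong: lithiation may occur at the wrong site, namely C8 of ring A (also flanked by two oxygens) or a benzylic OCH2 position, the latter followed by Wittig rearrangement.
- Fallback (sets out from 20, returns at 24):
  - Dilute HCl in MeOH/THF removes the methoxymethyl group to give the ring D phenol F9.
  - Friedel–Crafts C-acetylation ortho to the free hydroxyl (Ac2O, BF3·OEt2, CH2Cl2, 0 °C → rt) gives the 2-hydroxyacetophenone F10.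
  - Me2NCH(OMe)2 converts F10 into the hydroxy enaminone F11, which closes to 24 with HCl.

**Step 16.**
- What may go wrong: the electron-rich, 5-alkoxy-substituted chromone may be a sluggish acceptor, so that protodeboronation of 25 dominates. Facial selectivity may be insufficient and give a mixture of C2 epimers.
- Fallback (sets out from 22, returns at 26):
  - Claisen–Schmidt condensation of 22 with purchased 4-(benzyloxy)benzaldehyde (KOH, EtOH) gives the chalcone F12, still carrying the methoxymethyl ether.
  - HCl in MeOH gives the 2'-hydroxychalcone F13.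
  - Oxa-Michael closure (NaOAc, EtOH, reflux) gives 26 together with its (2R) epimer F14.
  - The two are diastereomers and are separated by chromatography. F14 is returned to the equilibration.

**Step 3.**
- What may go wrong: alkylation at the hydroxyl next to bromine, or double alkylation, would lower the supply of 5.
- Fallback (sets out from purchased 3-(benzyloxy)phenol in place of 4, returns at 5): amine-catalysed ortho-bromination (NBS, i-Pr2NH cat., CH2Cl2, 0 °C) installs bromine ortho to the hydroxyl and para to the benzyloxy group.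

## Further compounds

F1 | step 11 | [3-(benzyloxy)-2,4-dimethoxyphenyl]acetic acid | COc1ccc(CC(=O)O)c(OC)c1OCc1ccccc1
F2 | step 11 | 7-(benzyloxy)-4-[2,6-bis(benzyloxy)-4-(methoxymethoxy)phenyl]-3-[3-(benzyloxy)-2,4-dimethoxyphenyl]-2H-chromen-2-one | O=c1oc2cc(OCc3ccccc3)ccc2c(-c2c(OCc3ccccc3)cc(OCOC)cc2OCc2ccccc2)c1-c1ccc(OC)c(OCc2ccccc2)c1OC
F3 | step 11 | methyl 3-[4-(benzyloxy)-2-hydroxyphenyl]-3-[2,6-bis(benzyloxy)-4-(methoxymethoxy)phenyl]-2-[3-(benzyloxy)-2,4-dimethoxyphenyl]propanoate (racemic diastereomer mixture) | COC(=O)C(c1ccc(OC)c(OCc2ccccc2)c1OC)C(c1ccc(OCc2ccccc2)cc1O)c1c(OCc2ccccc2)cc(OCOC)cc1OCc1ccccc1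
F4 | step 11 | racemic trans lactone, (3R,4S) and (3S,4R) in equal amounts | COc1ccc([C@@H]2C(=O)Oc3cc(OCc4ccccc4)ccc3[C@H]2c2c(OCc3ccccc3)cc(OCOC)cc2OCc2ccccc2)c(OC)c1OCc1ccccc1.COc1ccc([C@H]2C(=O)Oc3cc(OCc4ccccc4)ccc3[C@@H]2c2c(OCc3ccccc3)cc(OCOC)cc2OCc2ccccc2)c(OC)c1OCc1ccccc1
F5 | step 11 | (3S,4R)-7-(benzyloxy)-4-[2,6-bis(benzyloxy)-4-(methoxymethoxy)phenyl]-3-[3-(benzyloxy)-2,4-dimethoxyphenyl]-3,4-dihydro-2H-chromen-2-one | COc1ccc([C@H]2C(=O)Oc3cc(OCc4ccccc4)ccc3[C@@H]2c2c(OCc3ccccc3)cc(OCOC)cc2OCc2ccccc2)c(OC)c1OCc1ccccc1
F6 | step 10 | 5-(benzyloxy)-2-{1-[2,6-bis(benzyloxy)-4-(methoxymethoxy)phenyl]-1-hydroxyethyl}phenol (racemic) | COCOc1cc(OCc2ccccc2)c(C(C)(O)c2ccc(OCc3ccccc3)cc2O)c(OCc2ccccc2)c1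
F7 | step 10 | 5-(benzyloxy)-2-{1-[2,6-bis(benzyloxy)-4-(methoxymethoxy)phenyl]ethenyl}phenol | COCOc1cc(OCc2ccccc2)c(C(=C)c2ccc(OCc3ccccc3)cc2O)c(OCc2ccccc2)c1
F8 | step 10 | 3-(benzyloxy)-1-bromo-2,4-dimethoxybenzene | COc1ccc(Br)c(OC)c1OCc1ccccc1
F9 | step 14 | 3,5-bis(benzyloxy)-4-[(3R,4S)-7-(benzyloxy)-3-[3-(benzyloxy)-2,4-dimethoxyphenyl]-3,4-dihydro-2H-chromen-4-yl]phenol | COc1ccc([C@@H]2COc3cc(OCc4ccccc4)ccc3[C@H]2c2c(OCc3ccccc3)cc(O)cc2OCc2ccccc2)c(OC)c1OCc1ccccc1
F10 | step 14 | 1-{2,4-bis(benzyloxy)-3-[(3R,4S)-7-(benzyloxy)-3-[3-(benzyloxy)-2,4-dimethoxyphenyl]-3,4-dihydro-2H-chromen-4-yl]-6-hydroxyphenyl}ethan-1-one | COc1ccc([C@@H]2COc3cc(OCc4ccccc4)ccc3[C@H]2c2c(OCc3ccccc3)cc(O)c(C(C)=O)c2OCc2ccccc2)c(OC)c1OCc1ccccc1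
F11 | step 14 | (2E)-1-{2,4-bis(benzyloxy)-3-[(3R,4S)-7-(benzyloxy)-3-[3-(benzyloxy)-2,4-dimethoxyphenyl]-3,4-dihydro-2H-chromen-4-yl]-6-hydroxyphenyl}-3-(dimethylamino)prop-2-en-1-one | COc1ccc([C@@H]2COc3cc(OCc4ccccc4)ccc3[C@H]2c2c(OCc3ccccc3)cc(O)c(C(=O)/C=C/N(C)C)c2OCc2ccccc2)c(OC)c1OCc1ccccc1
F12 | step 16 | (2E)-1-{2,4-bis(benzyloxy)-3-[(3R,4S)-7-(benzyloxy)-3-[3-(benzyloxy)-2,4-dimethoxyphenyl]-3,4-dihydro-2H-chromen-4-yl]-6-(methoxymethoxy)phenyl}-3-[4-(benzyloxy)phenyl]prop-2-en-1-one | COc1ccc([C@@H]2COc3cc(OCc4ccccc4)ccc3[C@H]2c2c(OCc3ccccc3)cc(OCOC)c(C(=O)/C=C/c3ccc(OCc4ccccc4)cc3)c2OCc2ccccc2)c(OC)c1OCc1ccccc1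
F13 | step 16 | (2E)-1-{2,4-bis(benzyloxy)-3-[(3R,4S)-7-(benzyloxy)-3-[3-(benzyloxy)-2,4-dimethoxyphenyl]-3,4-dihydro-2H-chromen-4-yl]-6-hydroxyphenyl}-3-[4-(benzyloxy)phenyl]prop-2-en-1-one | COc1ccc([C@@H]2COc3cc(OCc4ccccc4)ccc3[C@H]2c2c(OCc3ccccc3)cc(O)c(C(=O)/C=C/c3ccc(OCc4ccccc4)cc3)c2OCc2ccccc2)c(OC)c1OCc1ccccc1
F14 | step 16 | (2R)-5,7-bis(benzyloxy)-2-[4-(benzyloxy)phenyl]-6-[(3R,4S)-7-(benzyloxy)-3-[3-(benzyloxy)-2,4-dimethoxyphenyl]-3,4-dihydro-2H-chromen-4-yl]-2,3-dihydro-4H-chromen-4-one | COc1ccc([C@@H]2COc3cc(OCc4ccccc4)ccc3[C@H]2c2c(OCc3ccccc3)cc3c(c2OCc2ccccc2)C(=O)C[C@H](c2ccc(OCc4ccccc4)cc2)O3)c(OC)c1OCc1ccccc1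
F0 | step 3 | none | none
A1 | alternative 1 | 1-{2,4,6-trihydroxy-3-[(3R,4S)-7-(benzyloxy)-3-[3-(benzyloxy)-2,4-dimethoxyphenyl]-3,4-dihydro-2H-chromen-4-yl]phenyl}ethan-1-one | COc1ccc([C@@H]2COc3cc(OCc4ccccc4)ccc3[C@H]2c2c(O)cc(O)c(C(C)=O)c2O)c(OC)c1OCc1ccccc1
A2 | alternative 1 | 3-[(3R,4S)-7-(benzyloxy)-3-[3-(benzyloxy)-2,4-dimethoxyphenyl]-3,4-dihydro-2H-chromen-4-yl]-4-hydroxy-6-(2-oxopropyl)-2H-pyran-2-one | COc1ccc([C@@H]2COc3cc(OCc4ccccc4)ccc3[C@H]2c2c(O)cc(CC(C)=O)oc2=O)c(OC)c1OCc1ccccc1
A3 | alternative 2 | (3R,4S)-4-[4-(allyloxy)-2,6-bis(benzyloxy)phenyl]-7-(benzyloxy)-3-[3-(benzyloxy)-2,4-dimethoxyphenyl]-3,4-dihydro-2H-chromen-2-ol (anomer mixture at C2) | COc1ccc([C@@H]2C(O)Oc3cc(OCc4ccccc4)ccc3[C@H]2c2c(OCc3ccccc3)cc(OCC=C)cc2OCc2ccccc2)c(OC)c1OCc1ccccc1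
A4 | alternative 2 | 2-{[4-(allyloxy)-2,6-bis(benzyloxy)phenyl](benzenesulfonyl)methyl}-5-(benzyloxy)phenol (racemic) | O=S(=O)(c1ccccc1)C(c1ccc(OCc2ccccc2)cc1O)c1c(OCc2ccccc2)cc(OCC=C)cc1OCc1ccccc1
A5 | alternative 2 | [3-(benzyloxy)-2,4-dimethoxyphenyl]acetaldehyde | COc1ccc(CC=O)c(OC)c1OCc1ccccc1
A6 | alternative 3 | (3R,4S)-4-[4-(allyloxy)-2,6-bis(benzyloxy)phenyl]-7-(benzyloxy)-3-[3-(benzyloxy)-2,4-dimethoxyphenyl]-3,4-dihydro-2H-chromene | COc1ccc([C@@H]2COc3cc(OCc4ccccc4)ccc3[C@H]2c2c(OCc3ccccc3)cc(OCC=C)cc2OCc2ccccc2)c(OC)c1OCc1ccccc1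
A7 | alternative 3 | (2R)-1-[4-(allyloxy)-2,6-bis(benzyloxy)phenyl]-2-[3-(benzyloxy)-2,4-dimethoxyphenyl]-3-[3-(benzyloxy)phenoxy]propan-1-ol (epimer mixture at C1) | COc1ccc([C@H](COc2cccc(OCc3ccccc3)c2)C(O)c2c(OCc3ccccc3)cc(OCC=C)cc2OCc2ccccc2)c(OC)c1OCc1ccccc1
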